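**Remark on the chemistry:** the target (21) is achiral, so every intermediate with sp3 stereocentres is carried as a racemate or diastereomer mixture and drawn without configuration; all such centres are gone after step 12.

## The problem

Compound 21 is an achiral octaphenol: a biphenyl of two catechols (rings A and B), each carrying a 9-(2,6-dihydroxyphenyl)-9-oxononyl chain. Ring A is 1,3,4,5-tetrasubstituted (chain on C1, hydroxyls on C3 and C4, ring B on C5). Ring B is joined through C1', with its chain on C6' and hydroxyls on C3' and C4', so the biaryl bond lies next to an oxygen on one side and a long alkyl chain on the other. There is no stereocentre and, with only two ortho substituents, no stable axis; any sp3 centre made on the way controls nothing and only has to disappear. Each acyl group sits between the two hydroxyls of its resorcinol, a position that electrophilic acylation of a resorcinol does not reach, so it must come from a 1,3-dioxygenated benzene already functionalised at C2. The free catechols and acylresorcinols are air-sensitive and chelate metals, so all eight oxygens must stay masked or latent to the end, and the ketones should not meet enolate bases or hydrides. The enabling feature is ring A itself: the array C1–C2–C3(OH)–C4(OH)–C5–C6 is the aromatic tautomer of a cyclohex-3-ene-1,2-dione. That dione is the oxidised form of a cyclohex-3-ene-1,2-diol whose only double bond, C1=C2, carries no heteroatom and can be closed from two terminal alkenes of a chain that already holds ring B on sp3 C5.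

## Retrosynthesis

**21 ⇒ 20.** Six O–CH3 bonds are cut. Methyl ethers are the only masks that survive every reagent class of the route (organomagnesium, borane, amide base, hydride, palladium, ruthenium, two oxidations). Four of them lie ortho to a ketone and are cleaved with chelation assistance. Ring A needs no mask because its catechol is only created in the step before. The forward reaction must cleave six ethers without harming ketones or chains.

**20 ⇒ 18 (through 19).** No skeletal bond is cut; the oxidation level of ring A is lowered. Catechol 20 is the enol form of cyclohexenedione 19, which is the double oxidation product of diol 18. This trades an arene that would need a hindered biaryl coupling for a cyclohexene with three sp3 centres of no consequence. The oxidant must stop at the dione and must not take the catechol on to the quinone.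

**18 ⇒ 17.** The C1=C2 bond of ring A is cut as an alkene, opening the ring to acyclic diene diol 17 (C10 and C15 of the chain become C1 and C2). This is the only ring bond of 18 that is a C=C between two carbons free of heteroatoms, so it is the natural metathesis cut. The neighbouring choice, cutting the C5–C1' biaryl bond, would require a 1,3,4,5-tetrasubstituted ring A halide and a coupling next to an oxygen and a chain. In 17 ring B sits on an sp3 carbon and is introduced as an arylacetic ester. The forward reaction must close a six-membered ring between a monosubstituted and a 1,1-disubstituted alkene in the presence of free hydroxyls.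

**17 ⇒ 13 + 15.** The C3–C4 bond of ring A (C13–C14 of 17) is cut between the two carbinol carbons, giving aldehyde 13 and the three-carbon enol acetate 15 as an α-hydroxyallyl anion equivalent. This single cut delivers both oxygens and the vinyl group at once; building the diol from an alkene by dihydroxylation would compete with the 1,1-disubstituted alkene. The nucleophile must choose the aldehyde over two ketones. These are di-ortho-substituted aryl ketones, twisted and shielded, and allylindium reagents discriminate well.

**13 ⇒ 12 ⇒ 11.** Only oxidation levels change. The aldehyde and both ketones of 13 come from one oxidation of triol 12, which comes from hydride reduction of hydroxy ester 11. Keeping the two chain termini as carbinols from the start means that no enolisable ketone is present during the enolate alkylation and no ketone during the ester reduction, without a protecting group.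

**11 ⇒ 10 + 7.** The bond between ring A C1 (still an sp2 alkene carbon) and its chain is cut, giving vinyl bromide 10 and the B-alkyl-9-borabicyclononane 7. A B-alkyl Suzuki–Miyaura coupling makes this bond, and the same borane 7 serves both chains of 21.

**10 ⇒ 8 + 2,3-dibromopropene.** The C5–C6 bond of ring A is cut next to the benzylic carbon. The arylacetate enolate of 8 and the allylic bromide of 2,3-dibromopropene form it, and the reagent brings the vinyl bromide needed for the next coupling. This replaces a catalytic aldehyde allylation by the most reliable C–C bond formation available at this carbon.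

**8 ⇒ 6 + 7.** The bond between ring B C6' and its chain is cut, giving aryl bromide 6 and again borane 7. The order is fixed by mechanism. If the allyl unit were already present, the arylpalladium bromide would sit five atoms from a 1,1-disubstituted alkene and would cyclise to an indane by 5-exo carbopalladation. The aryl bromide is therefore consumed first.

**7 ⇒ 4 ⇒ 1 + 2; 6 ⇒ 5; 15 ⇒ 14.** Borane 7 is the 9-BBN adduct of terminal alkene 4. It is prepared once, as a stock solution under argon, and divided between the two couplings. Alkene 4 is the Grignard adduct of 8-bromooct-1-ene 1 and 2,6-dimethoxybenzaldehyde 2, which fixes the acyl position between the two oxygens. Bromide 6 comes from bromination of methyl homoveratrate 5 at its most activated position. Reagent 15 is the adduct of acrolein 14 and acetyl bromide.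

## Roads not taken

**Alternative 1:** The cut lies inside each acylresorcinol, at the ring bond between the acyl-bearing carbon and one oxygenated carbon, so both terminal rings unravel into methyl 5,7-dioxoalkanoate ends on a preformed biaryl (bis(dioxo ester) A2). Forward, NaOMe would make C6 of each terminus attack its own ester carbon and close two six-membered triketone rings at once, giving bis(2-acylcyclohexane-1,3-dione) A1.
- Merits: the acyl group ends up between the two oxygens by construction, with no directed metalation, and the twofold closure uses the symmetry of the termini.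
- Weak points: A1 is one oxidation level below an acylresorcinol, so two dehydrogenations are still needed on a late, strongly chelating intermediate, for which no mild general method exists. A2 needs two regiocontrolled 1,3-diketone assemblies on long chains. The key step builds the one part of 21 that can be bought in the right oxidation state, and leaves rings A and B and their bond to an arene coupling.
- Comparison: this road would need only four ether cleavages at the end, a real advantage over the six of step 13. The chosen plan sets against this that its acylresorcinols cost one step from aldehyde 2 and that four of its six ethers are the easily cleaved ortho-carbonyl ones.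

**Alternative 2:** The cut is at both C(=O)–CH2 bonds, leading back to biaryl diene A4 with two oct-7-enyl chains and two molecules of 2,6-dihydroxybenzaldehyde A5. Forward, [Rh(cod)Cl]2 (monovalent rhodium) with a bisphosphine would add the formyl C–H bond of A5 across each terminal alkene, chelation by the ortho hydroxyl holding the acylrhodium hydride against decarbonylation, to give A3, the target with both catechols as methyl ethers.
- Merits: it is the most convergent of the four plans, fully atom-economic, uses a commercial aldehyde with free phenols and would leave only four ether cleavages.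
- Weak points: the linear-to-branched ratio of hydroacylation on unactivated 1-alkenes depends on substrate and ligand and would have to hold twice in one molecule. Rhodium hydrides also move terminal alkenes along the chain, and A4 still requires the biaryl coupling and two chain attachments.
- Comparison: in step count this road is probably shorter than the chosen one, and that is its honest advantage. The chosen plan sets against it that no step depends on catalyst-controlled regioselectivity at an unbiased alkene and that all selectivity rests on substrate features (hindered ketones, ring size).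

**Alternative 3:** Ring B is cut at C2'–C3' and C4'–C5', back to 2-aryl-3-alkylbuta-1,3-diene A7 (ring A as the aryl group) and vinylene carbonate A8. Forward, a thermal [4+2] cycloaddition would close ring B as cyclohexene A6 with a cis-fused carbonate; hydrolysis, diol oxidation and tautomerisation would then give the ring B catechol.
- Merits: two skeletal bonds and both ring B oxygens arrive in one step, the symmetric dienophile raises no regiochemical question, and the endgame is the same diol-to-catechol logic as in the chosen plan.
- Weak points: A8 is a sluggish dienophile that asks for high temperature in a sealed vessel, conditions under which a 2,3-disubstituted diene can dimerise or polymerise. A7 needs its aryl–diene bond made next to a methoxy group. Ring A must first be built as a complete 1,3,4,5-substituted catechol ether by classical arene chemistry.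
- Comparison: this road forms two bonds in its key step against one in the chosen plan and is intermolecular and convergent there. The chosen plan sets against it a catalytic ring closure at 40 °C and a diene precursor made by one enolate alkylation and two cross-couplings from simple pieces.

Key step: step 11

## Route

**Step 1**
Reactants: 1 8-bromooct-1-ene; 2 2,6-dimethoxybenzaldehyde
Product: 4 1-(2,6-dimethoxyphenyl)non-8-en-1-ol (racemic), via oct-7-en-1-ylmagnesium bromide 3 (not isolated)
Conditions: Mg, I2 (cat.), THF, reflux; then 2, 0 °C → rt; aq. NH4Cl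
Reagents that add atoms: none
Why: Grignard formation from a primary bromide and 1,2-addition to a non-enolisable aromatic aldehyde; the carbinol centre forms racemic and is oxidised away in step 8.

**Step 2**
Reactants: 5 methyl 2-(3,4-dimethoxyphenyl)acetate
Product: 6 methyl 2-(2-bromo-4,5-dimethoxyphenyl)acetate
Conditions: NBS, MeCN, 0 °C → rt
Reagents that add atoms: N-bromosuccinimide, O=C1CCC(=O)N1Br
Why: Electrophilic aromatic bromination; the position para to the 3-methoxy group and ortho to the acetate arm is the most activated open site, and ionic conditions leave the benzylic CH2 alone.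

**Step 3**
Reactants: 4 1-(2,6-dimethoxyphenyl)non-8-en-1-ol
Product: 7 9-{9-[(9-borabicyclo[3.3.1]nonan-9-yl)oxy]-9-(2,6-dimethoxyphenyl)nonyl}-9-borabicyclo[3.3.1]nonane (racemic; kept as a THF stock solution under argon)
Conditions: 9-BBN dimer (2.2 equiv B–H), THF, 0 °C → rt, then 50 °C until gas evolution ends; stored under argon
Reagents that add atoms: 9-borabicyclo[3.3.1]nonane (9-BBN, supplied as its dimer), B1C2CCCC1CCC2
Why: Anti-Markovnikov hydroboration of the terminal alkene places boron on the terminal carbon, and the second equivalent converts the hydroxyl into the B-alkoxy borinate with loss of hydrogen, so one defined species results. B-alkyl-9-BBN compounds keep under inert gas, so a single batch supplies both couplings (steps 4 and 6).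

**Step 4**
Reactants: 7 9-{9-[(9-borabicyclo[3.3.1]nonan-9-yl)oxy]-9-(2,6-dimethoxyphenyl)nonyl}-9-borabicyclo[3.3.1]nonane; 6 methyl 2-(2-bromo-4,5-dimethoxyphenyl)acetate
Product: 8 methyl 2-{2-[9-(2,6-dimethoxyphenyl)-9-hydroxynonyl]-4,5-dimethoxyphenyl}acetate (racemic)
Conditions: 7 (THF solution, 1.3 equiv), 6, Pd(OAc)2, SPhos, 3 M aq. K3PO4, THF, 50 °C
Reagents that add atoms: none
Why: B-alkyl Suzuki–Miyaura coupling; aqueous phosphate forms the hydroxyborate that transfers its primary alkyl group to palladium and at the same time hydrolyses the B–O borinate back to the free hydroxyl. The biarylphosphine speeds oxidative addition into the electron-rich ortho-substituted bromide and reductive elimination outruns beta-hydride elimination. No alkene is yet within reach of the arylpalladium species.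

**Step 5**
Reactants: 8 methyl 2-{2-[9-(2,6-dimethoxyphenyl)-9-hydroxynonyl]-4,5-dimethoxyphenyl}acetate
Product: 10 methyl 4-bromo-2-{2-[9-(2,6-dimethoxyphenyl)-9-hydroxynonyl]-4,5-dimethoxyphenyl}pent-4-enoate (diastereomer mixture), via dilithium alkoxide enolate 9 (not isolated)
Conditions: LiN(SiMe3)2 (2.1 equiv), THF, −78 °C; then 2,3-dibromoprop-1-ene, −78 → −20 °C; aq. NH4Cl
Reagents that add atoms: 2,3-dibromoprop-1-ene, C=C(Br)CBr
Why: Ester enolate alkylation; once the hydroxyl is a lithium alkoxide the arylacetate alpha-proton is the only acidic site, and the allylic bromide reacts by SN2 while the vinylic bromide is inert. The new benzylic centre (later C5 of ring A) forms without control and is erased in step 12.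

**Step 6**
Reactants: 10 methyl 4-bromo-2-{2-[9-(2,6-dimethoxyphenyl)-9-hydroxynonyl]-4,5-dimethoxyphenyl}pent-4-enoate; 7 9-{9-[(9-borabicyclo[3.3.1]nonan-9-yl)oxy]-9-(2,6-dimethoxyphenyl)nonyl}-9-borabicyclo[3.3.1]nonane
Product: 11 methyl 13-(2,6-dimethoxyphenyl)-2-{2-[9-(2,6-dimethoxyphenyl)-9-hydroxynonyl]-4,5-dimethoxyphenyl}-13-hydroxy-4-methylidenetridecanoate (diastereomer mixture)
Conditions: 7 (THF solution, 1.3 equiv), 10, Pd(OAc)2, SPhos, 3 M aq. K3PO4, THF, 40 °C
Reagents that add atoms: none
Why: Second B-alkyl Suzuki–Miyaura coupling, now at a 2-bromo-1-alkene that undergoes oxidative addition readily; no aryl halide remains, so the alkenylpalladium species has no intramolecular partner, and the ester tolerates the phosphate base. The borinate oxygen is again released as the free hydroxyl by the aqueous base.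

**Step 7**
Reactants: 11 methyl 13-(2,6-dimethoxyphenyl)-2-{2-[9-(2,6-dimethoxyphenyl)-9-hydroxynonyl]-4,5-dimethoxyphenyl}-13-hydroxy-4-methylidenetridecanoate
Product: 12 13-(2,6-dimethoxyphenyl)-2-{2-[9-(2,6-dimethoxyphenyl)-9-hydroxynonyl]-4,5-dimethoxyphenyl}-4-methylidenetridecane-1,13-diol (diastereomer mixture)
Conditions: LiAlH4, THF, 0 °C; then H2O, 15% aq. NaOH
Reagents that add atoms: none
Why: Hydride reduction of the methyl ester to the primary alcohol; the substrate now holds neither halide nor ketone, so the ester is the only reducible group and the isolated alkene is inert.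

**Step 8**
Reactants: 12 13-(2,6-dimethoxyphenyl)-2-{2-[9-(2,6-dimethoxyphenyl)-9-hydroxynonyl]-4,5-dimethoxyphenyl}-4-methylidenetridecane-1,13-diol
Product: 13 13-(2,6-dimethoxyphenyl)-2-{2-[9-(2,6-dimethoxyphenyl)-9-oxononyl]-4,5-dimethoxyphenyl}-4-methylidene-13-oxotridecanal (racemic)
Conditions: Dess–Martin periodinane (excess), NaHCO3, CH2Cl2, 0 °C → rt
Reagents that add atoms: none
Why: Dess–Martin oxidation of all three alcohols in one operation gives the aldehyde and unveils both hindered aryl ketones; the bicarbonate buffer protects the enolisable alpha-aryl aldehyde, which is used without storage.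

**Step 9**
Reactants: 14 acrolein
Product: 15 3-bromoprop-1-en-1-yl acetate (E/Z mixture)
Conditions: acetyl bromide, ZnCl2 (cat.), CH2Cl2, −20 °C → rt
Reagents that add atoms: acetyl bromide, CC(Br)=O
Why: Lewis-acid-catalysed addition of the acyl bromide to the enal (1,2-addition, then allylic transposition of bromide) gives the gamma-bromo enol acetate; both alkene isomers serve in step 10.

**Step 10**
Reactants: 13 13-(2,6-dimethoxyphenyl)-2-{2-[9-(2,6-dimethoxyphenyl)-9-oxononyl]-4,5-dimethoxyphenyl}-4-methylidene-13-oxotridecanal; 15 3-bromoprop-1-en-1-yl acetate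
Product: 17 1-(2,6-dimethoxyphenyl)-12-{2-[9-(2,6-dimethoxyphenyl)-9-oxononyl]-4,5-dimethoxyphenyl}-13,14-dihydroxy-10-methylidenehexadec-15-en-1-one (diastereomer mixture), via monoacetate 16 (not isolated)
Conditions: 15, In powder, THF, 0 °C → rt; then K2CO3, MeOH, rt
Reagents that add atoms: none
Why: Barbier-type alpha-hydroxyallylation: indium inserts into the allylic C–Br bond and the gamma-acetoxyallylindium adds through its oxygen-bearing carbon to the aldehyde, the only unhindered carbonyl (both 2,6-dimethoxyaryl ketones are twisted and shielded). Methanolysis removes the acetate wherever acyl migration has left it; C3 and C4 of ring A form as a diastereomer mixture that converges in step 12.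

**Step 11**
Reactants: 17 1-(2,6-dimethoxyphenyl)-12-{2-[9-(2,6-dimethoxyphenyl)-9-oxononyl]-4,5-dimethoxyphenyl}-13,14-dihydroxy-10-methylidenehexadec-15-en-1-one
Product: 18 1-(2,6-dimethoxyphenyl)-9-(5-{2-[9-(2,6-dimethoxyphenyl)-9-oxononyl]-4,5-dimethoxyphenyl}-3,4-dihydroxycyclohex-1-en-1-yl)nonan-1-one (diastereomer mixture)
Conditions: RuCl2(=CHPh)(PCy3)(SIMes) (second-generation Grubbs catalyst, 5 mol%), 1,4-benzoquinone (10 mol%), CH2Cl2 (0.005 M), 40 °C
Reagents that add atoms: none
Why: Ring-closing olefin metathesis by the Chauvin mechanism: the ruthenium benzylidene first exchanges with the unhindered monosubstituted C15=C16 alkene beside the carbinol, the new alkylidene adds [2+2] to the 1,1-disubstituted C10 alkene six atoms away, and cycloreversion of the ruthenacyclobutane gives the C1=C2 bond of ring A and a ruthenium methylidene that continues the cycle, ethylene being lost. The closest known reaction type is RCM of 1,7-dienes with one 1,1-disubstituted terminus to trisubstituted cyclohexenes, including octa-1,7-diene-3,4-diols. Ring A closes as a six-membered carbocycle by joining the two alkene termini of one chain, the new double bond lying inside the ring. No stereocentre is formed; C3, C4 and C5 are untouched and every diastereomer of 17 gives a cyclohexene that converges in step 12. The step needs ring closure to beat intermolecular metathesis and alkene migration: the 1,1-disubstituted alkene does not homodimerise, the six-membered ring and high dilution disfavour oligomers, and benzoquinone intercepts ruthenium hydrides that would isomerise the allylic alcohol to a ketone. Aryl ketones, aryl ethers and free hydroxyls are tolerated by this catalyst.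

**Step 12**
Reactants: 18 1-(2,6-dimethoxyphenyl)-9-(5-{2-[9-(2,6-dimethoxyphenyl)-9-oxononyl]-4,5-dimethoxyphenyl}-3,4-dihydroxycyclohex-1-en-1-yl)nonan-1-one
Product: 20 1-(2,6-dimethoxyphenyl)-9-(5-{2-[9-(2,6-dimethoxyphenyl)-9-oxononyl]-4,5-dimethoxyphenyl}-3,4-dihydroxyphenyl)nonan-1-one, via cyclohexenedione 19 (not isolated)
Conditions: (COCl)2, DMSO, CH2Cl2, −78 °C; then Et3N, −78 → 0 °C
Reagents that add atoms: none
Why: Twofold Swern oxidation of the vicinal diol gives the cyclohex-3-ene-1,2-dione; triethylamine then enolises it at C5 and, vinylogously, at C6 to the aromatic catechol, which removes all three sp3 centres. Activated DMSO does not carry a catechol on to the quinone.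

**Step 13**
Reactants: 20 1-(2,6-dimethoxyphenyl)-9-(5-{2-[9-(2,6-dimethoxyphenyl)-9-oxononyl]-4,5-dimethoxyphenyl}-3,4-dihydroxyphenyl)nonan-1-one
Product: 21 1-(2,6-dihydroxyphenyl)-9-(5-{2-[9-(2,6-dihydroxyphenyl)-9-oxononyl]-4,5-dihydroxyphenyl}-3,4-dihydroxyphenyl)nonan-1-one
Conditions: BBr3 (excess), CH2Cl2, −78 °C → rt; then MeOH, H2O, 0 °C, under argon
Reagents that add atoms: none
Why: Lewis-acid aryl methyl ether cleavage; the four methoxy groups ortho to the ketones go first with chelation assistance and the veratrole pair of ring B on warming, while ketones, biaryl and alkyl chains are inert. Hydrolysis of the aryl borates releases the octaphenol.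

## Compound list

1 | 8-bromooct-1-ene | C=CCCCCCCBr | starting material
2 | 2,6-dimethoxybenzaldehyde | O=Cc1c(OC)cccc1OC | starting material
3 | oct-7-en-1-ylmagnesium bromide (formed in the flask) | C=CCCCCCC[Mg]Br | intermediate
4 | 1-(2,6-dimethoxyphenyl)non-8-en-1-ol (racemic) | C=CCCCCCCC(O)c1c(OC)cccc1OC | intermediate
5 | methyl 2-(3,4-dimethoxyphenyl)acetate | COC(=O)Cc1ccc(OC)c(OC)c1 | starting material
6 | methyl 2-(2-bromo-4,5-dimethoxyphenyl)acetate | COC(=O)Cc1cc(OC)c(OC)cc1Br | intermediate
7 | 9-{9-[(9-borabicyclo[3.3.1]nonan-9-yl)oxy]-9-(2,6-dimethoxyphenyl)nonyl}-9-borabicyclo[3.3.1]nonane (racemic; kept as a THF stock solution) | COc1cccc(OC)c1C(OB1C2CCCC1CCC2)CCCCCCCCB1C2CCCC1CCC2 | intermediate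
8 | methyl 2-{2-[9-(2,6-dimethoxyphenyl)-9-hydroxynonyl]-4,5-dimethoxyphenyl}acetate (racemic) | COC(=O)Cc1cc(OC)c(OC)cc1CCCCCCCCC(O)c1c(OC)cccc1OC | intermediate
9 | dilithium alkoxide ester enolate of 8 (formed in the flask) | COC(O[Li])=Cc1cc(OC)c(OC)cc1CCCCCCCCC(O[Li])c1c(OC)cccc1OC | intermediate
10 | methyl 4-bromo-2-{2-[9-(2,6-dimethoxyphenyl)-9-hydroxynonyl]-4,5-dimethoxyphenyl}pent-4-enoate (diastereomer mixture) | COC(=O)C(CC(Br)=C)c1cc(OC)c(OC)cc1CCCCCCCCC(O)c1c(OC)cccc1OC | intermediate
11 | methyl 13-(2,6-dimethoxyphenyl)-2-{2-[9-(2,6-dimethoxyphenyl)-9-hydroxynonyl]-4,5-dimethoxyphenyl}-13-hydroxy-4-methylidenetridecanoate (diastereomer mixture) | COC(=O)C(c1cc(OC)c(OC)cc1CCCCCCCCC(O)c1c(OC)cccc1OC)CC(=C)CCCCCCCCC(O)c1c(OC)cccc1OC | intermediate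
12 | 13-(2,6-dimethoxyphenyl)-2-{2-[9-(2,6-dimethoxyphenyl)-9-hydroxynonyl]-4,5-dimethoxyphenyl}-4-methylidenetridecane-1,13-diol (diastereomer mixture) | OCC(c1cc(OC)c(OC)cc1CCCCCCCCC(O)c1c(OC)cccc1OC)CC(=C)CCCCCCCCC(O)c1c(OC)cccc1OC | intermediate
13 | 13-(2,6-dimethoxyphenyl)-2-{2-[9-(2,6-dimethoxyphenyl)-9-oxononyl]-4,5-dimethoxyphenyl}-4-methylidene-13-oxotridecanal (racemic) | O=CC(c1cc(OC)c(OC)cc1CCCCCCCCC(=O)c1c(OC)cccc1OC)CC(=C)CCCCCCCCC(=O)c1c(OC)cccc1OC | intermediate
14 | acrolein | C=CC=O | starting material
15 | 3-bromoprop-1-en-1-yl acetate (E/Z mixture) | CC(=O)OC=CCBr | intermediate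
16 | 14-acetoxy-1-(2,6-dimethoxyphenyl)-12-{2-[9-(2,6-dimethoxyphenyl)-9-oxononyl]-4,5-dimethoxyphenyl}-13-hydroxy-10-methylidenehexadec-15-en-1-one (formed in the flask; diastereomer mixture, acetate partly migrated to O13) | C=CC(OC(C)=O)C(O)C(c1cc(OC)c(OC)cc1CCCCCCCCC(=O)c1c(OC)cccc1OC)CC(=C)CCCCCCCCC(=O)c1c(OC)cccc1OC | intermediate
17 | 1-(2,6-dimethoxyphenyl)-12-{2-[9-(2,6-dimethoxyphenyl)-9-oxononyl]-4,5-dimethoxyphenyl}-13,14-dihydroxy-10-methylidenehexadec-15-en-1-one (diastereomer mixture) | C=CC(O)C(O)C(c1cc(OC)c(OC)cc1CCCCCCCCC(=O)c1c(OC)cccc1OC)CC(=C)CCCCCCCCC(=O)c1c(OC)cccc1OC | intermediate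
18 | 1-(2,6-dimethoxyphenyl)-9-(5-{2-[9-(2,6-dimethoxyphenyl)-9-oxononyl]-4,5-dimethoxyphenyl}-3,4-dihydroxycyclohex-1-en-1-yl)nonan-1-one (diastereomer mixture) | OC1C=C(CCCCCCCCC(=O)c2c(OC)cccc2OC)CC(c2cc(OC)c(OC)cc2CCCCCCCCC(=O)c2c(OC)cccc2OC)C1O | intermediate
19 | 1-(2,6-dimethoxyphenyl)-9-(5-{2-[9-(2,6-dimethoxyphenyl)-9-oxononyl]-4,5-dimethoxyphenyl}-3,4-dioxocyclohex-1-en-1-yl)nonan-1-one (formed in the flask; racemic) | O=C1C=C(CCCCCCCCC(=O)c2c(OC)cccc2OC)CC(c2cc(OC)c(OC)cc2CCCCCCCCC(=O)c2c(OC)cccc2OC)C1=O | intermediate
20 | 1-(2,6-dimethoxyphenyl)-9-(5-{2-[9-(2,6-dimethoxyphenyl)-9-oxononyl]-4,5-dimethoxyphenyl}-3,4-dihydroxyphenyl)nonan-1-one | O=C(CCCCCCCCc1cc(O)c(O)c(-c2cc(OC)c(OC)cc2CCCCCCCCC(=O)c2c(OC)cccc2OC)c1)c1c(OC)cccc1OC | intermediate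
21 | 1-(2,6-dihydroxyphenyl)-9-(5-{2-[9-(2,6-dihydroxyphenyl)-9-oxononyl]-4,5-dihydroxyphenyl}-3,4-dihydroxyphenyl)nonan-1-one (CNP0305015.0) | O=C(CCCCCCCCc1cc(O)c(O)c(-c2cc(O)c(O)cc2CCCCCCCCC(=O)c2c(O)cccc2O)c1)c1c(O)cccc1O | target

## Step count and risks

Total: 13 steps. Longest linear sequence: 11 steps (steps 1, 3–8 and 10–13, from 1 to 21).

**Step 11 (key step).** Ring closure may lose to two processes. One is migration of the allylic alcohol double bond to a ketone through ruthenium hydrides. The other is slow engagement of the 1,1-disubstituted alkene, which lets oligomerisation through the vinyl carbinol ends take over; chelation of the free diol to ruthenium would slow some diastereomers further. Fallback: from 17, acetylation (Ac2O, pyridine, DMAP) should give diene diacetate F1, which has no free hydroxyl to chelate or isomerise. Ring-closing metathesis of F1 with the same ruthenium carbene should give cyclohexene diacetate F2, and methanolysis (K2CO3, MeOH) returns to 18.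

**Step 12.** Three things can go wrong. The oxidation may stall at the hydroxy ketone. The newly formed catecholate may be alkylated by residual activated DMSO (methylthiomethyl transfer). The electron-rich rings may be chlorinated by the chlorosulfonium salt. Fallback: from 18, oxidation is driven past the catechol on purpose with excess IBX in DMSO, which takes the diol through dione and catechol to ortho-quinone F3. Reduction of F3 with aqueous Na2S2O4 gives 20, so the over-oxidation that threatens the Swern route becomes the planned path.

**Step 10.** The alpha-aryl aldehyde may enolise and self-condense or oxidise in air before it is trapped, and the allylindium may form sluggishly or couple with itself. Fallback: from 13, allylboration replaces the Barbier reaction. Pinacol (Z)-3-(methoxymethoxy)allylboronate F4 is made in the flask from allyl methoxymethyl ether (sec-BuLi, then 2-isopropoxy-4,4,5,5-tetramethyl-1,3,2-dioxaborolane). It should add to the aldehyde alone, through a closed six-membered transition state, to give methoxymethyl ether F5 as a diastereomer mixture. Mild acid (HCl, MeOH) removes the acetal and gives 17.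

**Step 4.** Oxidative addition into the electron-rich, ortho-substituted aryl bromide may be slow, so that beta-hydride elimination of the alkylpalladium intermediate (reduced arene plus isomerised alkene) and partial ester hydrolysis take over. Loss of borane strength through air ingress during storage of the stock solution would have the same effect. Fallback: from 6 and 4, a Heck reaction (Pd(OAc)2, P(o-tol)3, Et3N, DMF, 100 °C) should give styrene F6 together with double-bond positional isomers. Hydrogenation (H2, Pd/C, EtOAc with a trace of Et3N to spare the benzylic alcohol) funnels all linear isomers to 8.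

## Further compounds

F1 | step 11 | 1-(2,6-dimethoxyphenyl)-12-{2-[9-(2,6-dimethoxyphenyl)-9-oxononyl]-4,5-dimethoxyphenyl}-10-methylidene-1-oxohexadec-15-ene-13,14-diyl diacetate (diastereomer mixture) | C=CC(OC(C)=O)C(OC(C)=O)C(c1cc(OC)c(OC)cc1CCCCCCCCC(=O)c1c(OC)cccc1OC)CC(=C)CCCCCCCCC(=O)c1c(OC)cccc1OC
F2 | step 11 | 4-[9-(2,6-dimethoxyphenyl)-9-oxononyl]-6-{2-[9-(2,6-dimethoxyphenyl)-9-oxononyl]-4,5-dimethoxyphenyl}cyclohex-3-ene-1,2-diyl diacetate (diastereomer mixture) | CC(=O)OC1C=C(CCCCCCCCC(=O)c2c(OC)cccc2OC)CC(c2cc(OC)c(OC)cc2CCCCCCCCC(=O)c2c(OC)cccc2OC)C1OC(C)=O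
F3 | step 12 | 5-[9-(2,6-dimethoxyphenyl)-9-oxononyl]-3-{2-[9-(2,6-dimethoxyphenyl)-9-oxononyl]-4,5-dimethoxyphenyl}cyclohexa-3,5-diene-1,2-dione | O=C1C=C(CCCCCCCCC(=O)c2c(OC)cccc2OC)C=C(c2cc(OC)c(OC)cc2CCCCCCCCC(=O)c2c(OC)cccc2OC)C1=O
F4 | step 10 | 2-[(Z)-3-(methoxymethoxy)prop-2-en-1-yl]-4,4,5,5-tetramethyl-1,3,2-dioxaborolane | COCO/C=C\CB1OC(C)(C)C(C)(C)O1
F5 | step 10 | 1-(2,6-dimethoxyphenyl)-12-{2-[9-(2,6-dimethoxyphenyl)-9-oxononyl]-4,5-dimethoxyphenyl}-13-hydroxy-14-(methoxymethoxy)-10-methylidenehexadec-15-en-1-one (diastereomer mixture) | C=CC(OCOC)C(O)C(c1cc(OC)c(OC)cc1CCCCCCCCC(=O)c1c(OC)cccc1OC)CC(=C)CCCCCCCCC(=O)c1c(OC)cccc1OC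
F6 | step 4 | methyl 2-{2-[(E)-9-(2,6-dimethoxyphenyl)-9-hydroxynon-1-en-1-yl]-4,5-dimethoxyphenyl}acetate (racemic) | COC(=O)Cc1cc(OC)c(OC)cc1/C=C/CCCCCCC(O)c1c(OC)cccc1OC
A1 | alternative 1 | biaryl bis(2-acylcyclohexane-1,3-dione) | O=C(CCCCCCCCc1cc(OC)c(OC)c(-c2cc(OC)c(OC)cc2CCCCCCCCC(=O)C2C(=O)CCCC2=O)c1)C1C(=O)CCCC1=O
A2 | alternative 1 | biaryl bis(methyl 5,7-dioxoalkanoate) | COC(=O)CCCC(=O)CC(=O)CCCCCCCCc1cc(OC)c(OC)c(-c2cc(OC)c(OC)cc2CCCCCCCCC(=O)CC(=O)CCCC(=O)OC)c1
A3 | alternative 2 | target with both catechols as methyl ethers | O=C(CCCCCCCCc1cc(OC)c(OC)c(-c2cc(OC)c(OC)cc2CCCCCCCCC(=O)c2c(O)cccc2O)c1)c1c(O)cccc1O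
A4 | alternative 2 | 3,4,4',5'-tetramethoxy-5,2'-bis(oct-7-en-1-yl)biphenyl (ring A and ring B numbering as in the target) | C=CCCCCCCc1cc(OC)c(OC)c(-c2cc(OC)c(OC)cc2CCCCCCC=C)c1
A5 | alternative 2 | 2,6-dihydroxybenzaldehyde | O=Cc1c(O)cccc1O
A6 | alternative 3 | cis-fused cyclohexene carbonate (racemic, relative configuration shown) | O=C1O[C@H]2CC(c3cc(CCCCCCCCC(=O)c4c(OC)cccc4OC)cc(OC)c3OC)=C(CCCCCCCCC(=O)c3c(OC)cccc3OC)C[C@H]2O1
A7 | alternative 3 | 2-aryl-3-alkylbuta-1,3-diene | C=C(c1cc(CCCCCCCCC(=O)c2c(OC)cccc2OC)cc(OC)c1OC)C(=C)CCCCCCCCC(=O)c1c(OC)cccc1OC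
A8 | alternative 3 | vinylene carbonate | O=C1OC=CO1
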